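## Structural features

The target is a stilbenoid trimer made of two 2,3-diaryl-2,3-dihydrobenzofurans. Ring A is fused to a resorcinol-type benzene ring and carries a 4-hydroxyphenyl group on C2, a (Z)-4-hydroxystyryl group on C4 and a phenol on C6. Its C3 is bonded to C5' of ring B, whose benzene ring is catechol-derived (O1' and the 7'-OH are neighbours) and which carries a 4-hydroxyphenyl group on C2' and a 3,5-dihydroxyphenyl group on C3'. The four stereocentres form two vicinal trans pairs, C2/C3 (S,S) and C2'/C3' (R,R). The pairs are separated by the ring B arene, so neither can direct the other and each needs its own reagent control. Fragile elements are the Z-stilbene (acid, light, over-reduction), seven oxidisable phenols and the two O–C2 bonds, which are para-hydroxybenzylic ethers that ionise under acid. That ionisation makes C2 and C2' thermodynamically correctable, whereas C3 and C3' are fixed once formed. The real difficulty is the congested ring A (C3 lies between the C2 aryl group and the C4 side chain) and the absolute control of C3 and C3'. The key step uses the fact that the arene on C3' is a plain resorcinol with one carbon substituent: its six carbons map onto a tetraketide chain whose starter carbonyl is the carbon attached to C3', so the ring can be grown from a C3' carboxyl group, which is what a carbene C–H insertion leaves on C3' when it sets C2'.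

## Logic of the disconnections

32 to 31: the seven O–Si bonds are cut. The last step must be neutral and mild because of the Z-olefin and the benzylic ethers. The gain is a non-polar precursor; the demand is a buffered fluoride source so that the liberated phenoxides are not oxidised.

31 to 30: the two olefinic C–H bonds are removed to give the alkyne. The Z geometry then comes from syn delivery of hydrogen, with no olefination mixture. The demand is that the reduction stops at the alkene.

30 to 28 and 29: the C4–C(sp) bond is cut. This is the last convergent union and leaves a bromine on C4 that is inert in all earlier steps. The demand is a coupling next to the crowded C3 at a temperature the silyl ethers tolerate.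

28 to 27 to 26: six O–Si bonds, then six O–CH3 bonds and the configuration of C2. Methyl ethers are the only groups that survive the polyanion, hydroxide and carbene steps, so they are exchanged for silyl groups at the stage where the molecule has no olefin. The same Lewis acid is used to equilibrate C2 to trans. The demand is that C3 neither ionises nor eliminates.

26 to 24 (through 25): the C2–C3 bond of ring A is cut, which reveals a diaryl carbene inserting into the benzylic C–H of an aryl benzyl ether. This is chosen because C3 can only be set by a catalyst. The gain is that ring A opens to a benzophenone hydrazone. The demand is that the chiral dirhodium catalyst copes with the ortho bromine; the cis product is acceptable because C2 is corrected later.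

24 to 23 to 22 to 17 and 20: the C=N bond, the ketone oxidation level and the C3–C5' bond are cut. This is the only bond between the two halves and it is made from an aryllithium and an aldehyde. The demand is that bromine–lithium exchange on 17 beats benzylic deprotonation and that the second bromide, in 20, is ignored.

20 to 19 and 3, and 19 to 18: the benzylic O–CH2 bond, then the O–CH3 bond ortho to the formyl group. Chelation by the aldehyde makes that one ether cleavable selectively.

17 to 16 to 14 (through 15): two O–CH3 bonds and the aryl–CO2 bond. The extra carboxyl group is the price of the aldol fold and is trimmed as in the biosynthesis. The demand is hydrolysis of a hindered, deactivated ester.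

14 to 12 (key): the aromatic bond between the carbon bearing C3' and the ester-bearing carbon (C7–C2 of the chain) is cut and two molecules of water are added back. The whole arene is reduced to a linear acyl chain on C3'. The demand is aldol closure in preference to Claisen closure and lactonisation, with C3' untouched.

12 to 9 and 10: the C6–C7 bond is cut. The full seven-carbon chain arrives in one acylation of a polyanion. The demand is that acylation beats proton transfer from C3' of 9.

9 to 8 to 6 (through 7): the amide C–N bond, the C3' epimer, then the C2'–C3' bond by carbene C–H insertion, which sets C2'. The gain is an acyclic aryldiazoacetate. The demand is enantiotopic discrimination of the two benzylic hydrogens.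

6 to 4 and 5, 4 to 2 and 3, 2 to 1: the aryl–C(diazo) bond, the O–CH2 bond and the carbon–iodine bond. All three are standard and leave commercial materials.

## Other disconnections considered

Alternative 1: The cut is the C3–C3a bond of ring A, with the pyranone of a flavanone as its source. In the forward direction, near-UV photolysis of the diazo ketone A1 in methanol gives a Wolff ring contraction to the 3-carboxylate, equilibrated by methoxide to the trans ester A2.
- In its favour: C2 is unchanged by the rearrangement and can come from well-developed asymmetric routes to flavanones; the trans relation then follows by simple epimerisation, and no hindered diaryl diazo compound is needed. On these two points it is the equal of the chosen plan for ring B and better than it for ring A.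
- Against it here: diazo transfer next to C2 of a flavanone invites retro-oxa-Michael opening, which would racemise C2. A2 also carries an ester where the target has the ring B arene, so the C3–C5' bond or the whole ring B benzene ring still has to be made at a hindered secondary centre, and the resorcinol ring after that.
- Comparison: both plans rest on diazo/carbene chemistry. The chosen plan uses its ester once, to grow the resorcinol, and joins the halves by a simple aryllithium addition; Alternative 1 would need two arene constructions or a decarboxylative arylation, so it is expected to be longer.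

Alternative 2: The cuts are O1'–C7a' and the carbinol C–H of ring B. In the forward direction, asymmetric transfer hydrogenation of the racemising ketone A3 under dynamic kinetic resolution is followed in the same flask by intramolecular displacement of fluoride, giving A4.
- In its favour: the 3,5-dioxygenated ring is present from the start, so no arene has to be built; both stereocentres are set in one operation; the ester is a handle for the union. In step economy for ring B it is clearly better than the chosen plan (a few steps against nine).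
- Against it here: the selectivity depends on the catalyst telling two aryl groups apart on the alpha carbon, which is less secure than telling an aryl from an alkyl group. Any erosion gives diastereomers that differ only at C3'.
- Comparison: the chosen plan sets C2' by a catalyst-controlled insertion and C3' by thermodynamics, two independent and well-understood controls, and pays for this with the polyketide detour. Mechanistically Alternative 2 is the simpler ionic sequence.

Alternative 3: The cuts are C7a–C7 and C5–C6 of the ring A benzene ring. In the forward direction, heating cyclobutenone A5 with siloxyalkyne A6 gives, by ring opening, (2+2) cycloaddition, second ring opening and 6-pi electrocyclisation, the fully substituted phenol A7.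
- In its favour: every substituent of the crowded ring A is placed without regiochemical doubt, the two oxygens are differentiated, the alkyne for the Z-olefin is already present, and the side-chain stereocentres can be set by reliable acyclic chemistry. On regiocontrol of ring A it is better than the chosen plan, and it avoids the hindered carbene.
- Against it here: A5 with its stereogenic side chain needs a multistep synthesis and must survive heating. In A7 the oxygen on C2 is the silyl ether oxygen, not the ring oxygen, so an invertive closure would give the cis ring. The closure must therefore be ionising (thermodynamic), which is the same reliance on equilibration at C2 as in the chosen plan, or the carbinol epimer is needed.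
- Comparison: A7 already contains ring B, so this plan does not replace the key step but only the union and ring A closure, with a longer sequence than steps 12 to 15.

Key step: step 7

Remarks and assumptions:
- Numbering: ring A atoms are unprimed, ring B atoms primed; the chain of 12 runs from C1 (ester) to C7 (carbonyl on C3').
- Compounds 12 and 14 were checked against the target. Both carry the (2R,3R) trans ring B with bromine on C5' and methoxy on C7', so no correction of connectivity or configuration was needed.
- What is changed is the way 12 is made. The chain is attached in one acylation of a preformed trianion by an N-methoxy-N-methylamide, so the aryl bromide never meets free amide base, no diazomethane is needed, and enolisation of the acyl donor is limited.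
- Compounds 10, 18 and 29 are taken as catalogue compounds.
- The catalyst antipode in step 4 is that expected by analogy with related benzyl ether insertions. If the sense of induction proves opposite, the mirror-image catalyst is used and nothing else changes. In step 15 the enantiomer of the catalyst is chosen so that 26 is formed.

## Route

Step 1
Reactants: 1 4-bromo-2-methoxyphenol
Product: 2 4-bromo-2-iodo-6-methoxyphenol
Conditions: NIS (1.05 equiv), TsOH·H2O (10 mol %), MeCN, 0 °C to rt
Reagents that add atoms: N-iodosuccinimide, O=C1CCC(=O)N1I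
Why: Electrophilic aromatic iodination; the free hydroxyl is the strongest director and its para position is blocked by bromine, so iodine enters the one free ortho position.

Step 2
Reactants: 2 4-bromo-2-iodo-6-methoxyphenol; 3 4-methoxybenzyl chloride
Product: 4 5-bromo-1-iodo-3-methoxy-2-[(4-methoxyphenyl)methoxy]benzene
Conditions: K2CO3, Bu4NI (cat.), DMF, 50 °C
Reagents that add atoms: none
Why: Williamson ether synthesis on a phenoxide with a reactive benzylic chloride; the benzylic CH2 introduced here becomes C2' and its aryl group the C2' substituent.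

Step 3
Reactants: 4 5-bromo-1-iodo-3-methoxy-2-[(4-methoxyphenyl)methoxy]benzene; 5 ethyl diazoacetate
Product: 6 ethyl 2-{5-bromo-3-methoxy-2-[(4-methoxyphenyl)methoxy]phenyl}-2-diazoacetate
Conditions: Pd(PPh3)4 (5 mol %), Ag2CO3 (0.5 equiv), Et3N (1.3 equiv), toluene, rt
Reagents that add atoms: none
Why: Palladium-catalysed cross-coupling of an aryl iodide with the C–H bond of an acceptor diazo ester; zerovalent palladium inserts into the carbon–iodine bond much faster than into the carbon–bromine bond at room temperature and the diazo group is retained.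

Step 4
Reactants: 6 ethyl 2-{5-bromo-3-methoxy-2-[(4-methoxyphenyl)methoxy]phenyl}-2-diazoacetate
Product: 8 ethyl (2R,3R)-5-bromo-7-methoxy-2-(4-methoxyphenyl)-2,3-dihydro-1-benzofuran-3-carboxylate, via cis ester 7 (not isolated)
Conditions: Rh2(S-PTTL)4 [dirhodium tetrakis(N-phthaloyl-(S)-tert-leucinate)] (1 mol %), toluene, −60 to −20 °C; then NaOEt (0.3 equiv), EtOH, rt
Reagents that add atoms: none
Why: Intramolecular 1,5 C–H insertion of a donor/acceptor rhodium carbene into the para-methoxybenzylic ether C–H closes the dihydrofuran; the chiral carboxylate ligands select one enantiotopic hydrogen and so set C2' (R), giving the kinetic cis ester 7 (2R,3S). Catalytic ethoxide then epimerises the ester-bearing C3' to the more stable trans arrangement without touching C2'.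

Step 5
Reactants: 8 ethyl (2R,3R)-5-bromo-7-methoxy-2-(4-methoxyphenyl)-2,3-dihydro-1-benzofuran-3-carboxylate
Product: 9 (2R,3R)-5-bromo-N,7-dimethoxy-2-(4-methoxyphenyl)-N-methyl-2,3-dihydro-1-benzofuran-3-carboxamide
Conditions: MeNH(OMe)·HCl (2 equiv), i-PrMgCl (4 equiv), THF, −20 °C
Reagents that add atoms: N,O-dimethylhydroxylamine hydrochloride, CNOC.Cl
Why: Direct aminolysis of the ester by the chloromagnesium amide made in the flask; it is fast at low temperature, so the trans centre alpha to the carbonyl is kept, and the electron-rich aryl bromide does not undergo halogen–magnesium exchange under these conditions.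

Step 6
Reactants: 9 (2R,3R)-5-bromo-N,7-dimethoxy-2-(4-methoxyphenyl)-N-methyl-2,3-dihydro-1-benzofuran-3-carboxamide; 10 methyl 3,5-dioxohexanoate
Product: 12 methyl 7-[(2R,3R)-5-bromo-7-methoxy-2-(4-methoxyphenyl)-2,3-dihydro-1-benzofuran-3-yl]-3,5,7-trioxoheptanoate, via trilithium trianion of methyl 3,5-dioxohexanoate 11 (not isolated)
Conditions: 10 (2.2 equiv), LiN(i-Pr)2 (6.6 equiv), THF, −78 to 0 °C; then 9, −78 to −20 °C; AcOH, −78 °C; crude 12 (enol mixture) used at once
Reagents that add atoms: none
Why: Acylation of a beta-polycarbonyl polyanion at its terminal, least stabilised carbanion forms the C6–C7 bond. The N-methoxy-N-methylamide gives a chelated tetrahedral intermediate that persists until the quench, so there is no over-addition and the product does not quench the nucleophile; the aryl bromide meets no free amide base.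

Step 7
Reactants: 12 methyl 7-[(2R,3R)-5-bromo-7-methoxy-2-(4-methoxyphenyl)-2,3-dihydro-1-benzofuran-3-yl]-3,5,7-trioxoheptanoate
Product: 14 methyl 2-[(2R,3R)-5-bromo-7-methoxy-2-(4-methoxyphenyl)-2,3-dihydro-1-benzofuran-3-yl]-4,6-dihydroxybenzoate, via cyclic aldol adduct 13 (not isolated)
Conditions: aq. KOH (1 mol/L, 5 equiv), THF, 0 °C to rt, argon; then aq. HCl to pH 3, rt
Reagents that add atoms: none
Why: In aqueous hydroxide 12 is a polyenolate in which C2, flanked by the ester and the C3 ketone, is the most nucleophilic carbon and the terminal C7 carbonyl, conjugated to one enolate only, is the most electrophilic; C2 adds to C7 in an intramolecular aldol reaction to give the six-membered carbinol 13. Loss of water and enolisation of the C3 and C5 carbonyls then give the benzene ring, completed on acidification. The closest known reaction type is the biomimetic aldol cyclisation of 3,5,7-triketo esters to 6-substituted 2,4-dihydroxybenzoates, the chemical counterpart of the stilbene synthase fold. The ring closes in the 6-(enolendo)-exo-trig mode and C2–C7 is the only new skeletal bond. No lasting stereocentre is formed, since the carbinol carbon and C2 of 13 become aromatic. The step needs aldol closure to win over Claisen closure (C6 to the ester carbon) and over lactonisation to pyrones; water as solvent and potassium as counter-ion, with no chelating divalent metal to activate the ester, favour the aldol path. C3' should keep its configuration because the C7 carbonyl is enolised towards C6, because beta-elimination of the ring aryloxide would be a reverse 5-endo-trig process with poor orbital overlap, and because trans is the thermodynamic arrangement in any case.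

Step 8
Reactants: 14 methyl 2-[(2R,3R)-5-bromo-7-methoxy-2-(4-methoxyphenyl)-2,3-dihydro-1-benzofuran-3-yl]-4,6-dihydroxybenzoate
Product: 16 5-[(2R,3R)-5-bromo-7-methoxy-2-(4-methoxyphenyl)-2,3-dihydro-1-benzofuran-3-yl]benzene-1,3-diol, via resorcylic acid 15 (not isolated)
Conditions: KOH (20 equiv), H2O/1,4-dioxane (1:1), 100 °C; then HCl to pH 2, 80 °C
Reagents that add atoms: none
Why: Saponification of the hindered salicylate-type ester followed by protodecarboxylation; 2,4-dihydroxybenzoic acids lose CO2 readily through ipso protonation of the electron-rich ring. C3' is now a triaryl-type methine and is not base-labile.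

Step 9
Reactants: 16 5-[(2R,3R)-5-bromo-7-methoxy-2-(4-methoxyphenyl)-2,3-dihydro-1-benzofuran-3-yl]benzene-1,3-diol
Product: 17 (2R,3R)-5-bromo-3-(3,5-dimethoxyphenyl)-7-methoxy-2-(4-methoxyphenyl)-2,3-dihydro-1-benzofuran
Conditions: MeI (3 equiv), K2CO3, acetone, reflux
Reagents that add atoms: iodomethane, CI
Why: Williamson O-methylation of the two phenols; methyl ethers are needed to survive the organolithium, hydrazine and carbene steps that follow.

Step 10
Reactants: 18 2-bromo-4,6-dimethoxybenzaldehyde
Product: 19 2-bromo-6-hydroxy-4-methoxybenzaldehyde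
Conditions: BCl3 (1.2 equiv), CH2Cl2, −78 to 0 °C
Reagents that add atoms: none
Why: Chelation-controlled ether cleavage; boron bound to the formyl oxygen delivers chloride only to the ortho methyl ether, leaving the para one.

Step 11
Reactants: 19 2-bromo-6-hydroxy-4-methoxybenzaldehyde; 3 4-methoxybenzyl chloride
Product: 20 2-bromo-4-methoxy-6-[(4-methoxyphenyl)methoxy]benzaldehyde
Conditions: K2CO3, Bu4NI (cat.), DMF, 60 °C
Reagents that add atoms: none
Why: Williamson ether synthesis; this benzylic CH2 becomes C2 of ring A and its aryl group the C2 substituent.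

Step 12
Reactants: 17 (2R,3R)-5-bromo-3-(3,5-dimethoxyphenyl)-7-methoxy-2-(4-methoxyphenyl)-2,3-dihydro-1-benzofuran; 20 2-bromo-4-methoxy-6-[(4-methoxyphenyl)methoxy]benzaldehyde
Product: 22 {2-bromo-4-methoxy-6-[(4-methoxyphenyl)methoxy]phenyl}[(2R,3R)-3-(3,5-dimethoxyphenyl)-7-methoxy-2-(4-methoxyphenyl)-2,3-dihydro-1-benzofuran-5-yl]methanol (both carbinol epimers), via aryllithium 21 (not isolated)
Conditions: n-BuLi (1.05 equiv), THF, −78 °C; then 20, −78 °C; aq. NH4Cl
Reagents that add atoms: none
Why: Bromine–lithium exchange, faster at −78 °C than deprotonation at C2' or C3', then 1,2-addition to the aldehyde, which is faster than exchange with the aryl bromide of 20. The carbinol centre is not controlled because it is oxidised in the next step.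

Step 13
Reactants: 22 the diaryl carbinol from step 12
Product: 23 {2-bromo-4-methoxy-6-[(4-methoxyphenyl)methoxy]phenyl}[(2R,3R)-3-(3,5-dimethoxyphenyl)-7-methoxy-2-(4-methoxyphenyl)-2,3-dihydro-1-benzofuran-5-yl]methanone
Conditions: Dess–Martin periodinane (1.3 equiv), CH2Cl2, rt
Reagents that add atoms: none
Why: Dess–Martin oxidation of a doubly benzylic secondary alcohol; neutral conditions leave the benzyl ether and the dihydrofuran untouched.

Step 14
Reactants: 23 the diaryl ketone from step 13
Product: 24 hydrazone of 23 (C=N–NH2 in place of C=O; E/Z mixture)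
Conditions: N2H4·H2O (30 equiv), AcOH (cat.), n-BuOH, 110 °C, sealed tube
Reagents that add atoms: hydrazine hydrate, NN.O
Why: Acid-catalysed condensation of a ketone with hydrazine; forcing conditions are chosen because the carbonyl has two ortho substituents on one side, and nothing else in the molecule reacts with hydrazine.

Step 15
Reactants: 24 the hydrazone from step 14
Product: 26 (2R,3S)-4-bromo-3-[(2R,3R)-3-(3,5-dimethoxyphenyl)-7-methoxy-2-(4-methoxyphenyl)-2,3-dihydro-1-benzofuran-5-yl]-6-methoxy-2-(4-methoxyphenyl)-2,3-dihydro-1-benzofuran, via diaryldiazomethane 25 (not isolated)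
Conditions: MnO2 (8 equiv), CH2Cl2, 0 °C, dark; filtration; then Rh2(PTAD)4 [dirhodium tetrakis((1-adamantyl)(phthalimido)acetate)] (1 mol %, the enantiomer that delivers the S centre at C3), CH2Cl2, −20 °C to rt
Reagents that add atoms: none
Why: Dehydrogenation of the hydrazone gives the diaryldiazomethane, and intramolecular 1,5 C–H insertion of the donor/donor rhodium carbene into the benzylic ether C–H then closes ring A, a known enantioselective entry to cis-2,3-diaryl-2,3-dihydrobenzofurans. The chiral dirhodium carboxylate sets C3 (S) independently of ring B; the kinetic product is cis (2R,3S), and any minor ring A antipode is a diastereomer that can be removed.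

Step 16
Reactants: 26 the cis ring A hexamethyl ether from step 15
Product: 27 5-[(2R,3R)-5-[(2S,3S)-4-bromo-6-hydroxy-2-(4-hydroxyphenyl)-2,3-dihydro-1-benzofuran-3-yl]-7-hydroxy-2-(4-hydroxyphenyl)-2,3-dihydro-1-benzofuran-3-yl]benzene-1,3-diol
Conditions: BBr3 (15 equiv), CH2Cl2, −78 °C to rt; MeOH, then H2O
Reagents that add atoms: none
Why: Lewis acid cleavage of the six aryl methyl ethers at a stage without an olefin. Boron on O1 of ring A lets the O1–C2 bond ionise reversibly to a para-oxygenated benzylic cation, so C2 should equilibrate from cis (2R) to the more stable trans (2S) arrangement, while C3 and C3' have no ionisable bond and C2' is already trans.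

Step 17
Reactants: 27 the hexaphenol bromide from step 16
Product: 28 hexakis(tert-butyldimethylsilyl) ether of 27 (all six phenols silylated, configuration unchanged)
Conditions: TBSCl (9 equiv), imidazole (18 equiv), DMF, rt
Reagents that add atoms: tert-butyldimethylsilyl chloride, CC(C)(C)[Si](C)(C)Cl
Why: Imidazole-promoted silylation of phenols; it gives a non-polar intermediate whose protecting groups can be removed by fluoride in the presence of the Z-olefin.

Step 18
Reactants: 28 the hexasilyl bromide from step 17; 29 tert-butyl(4-ethynylphenoxy)dimethylsilane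
Product: 30 diarylalkyne: 28 with the bromine on C4 of ring A replaced by a 2-[4-(tert-butyldimethylsilyloxy)phenyl]ethynyl group
Conditions: Pd(PhCN)2Cl2 (5 mol %), P(t-Bu)3 (10 mol %), CuI (5 mol %), i-Pr2NH, 1,4-dioxane, rt to 45 °C
Reagents that add atoms: none
Why: Sonogashira coupling; the bulky electron-rich phosphine allows oxidative addition into the ortho-substituted aryl bromide near room temperature, and the amine base leaves the aryl silyl ethers intact.

Step 19
Reactants: 30 the diarylalkyne from step 18
Product: 31 heptakis(tert-butyldimethylsilyl) ether of the target, (Z)-alkene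
Conditions: H2 (1 atm), Pd/CaCO3 poisoned with Pb(OAc)2 (Lindlar catalyst), quinoline, EtOAc, rt, dark, stopped after one equivalent
Reagents that add atoms: none
Why: Lindlar semihydrogenation; syn addition of hydrogen on the poisoned palladium surface gives the Z-alkene, and the hindered diaryl alkene is reduced further only slowly.

Step 20
Reactants: 31 the heptasilyl Z-stilbene from step 19
Product: 32 5-[(2R,3R)-7-hydroxy-5-[(2S,3S)-6-hydroxy-2-(4-hydroxyphenyl)-4-[(Z)-2-(4-hydroxyphenyl)ethenyl]-2,3-dihydro-1-benzofuran-3-yl]-2-(4-hydroxyphenyl)-2,3-dihydro-1-benzofuran-3-yl]benzene-1,3-diol (the target)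
Conditions: Bu4NF (8 equiv), AcOH (8 equiv), THF, 0 °C, argon, dark
Reagents that add atoms: none
Why: Fluoride cleavage of aryl silyl ethers; the acetic acid buffer keeps the phenols protonated, so neither the Z-olefin nor the benzylic ethers are exposed to acid or strong base.

## Compound list

1 | 4-bromo-2-methoxyphenol | COc1cc(Br)ccc1O | starting material
2 | 4-bromo-2-iodo-6-methoxyphenol | Ic1cc(Br)cc(OC)c1O | intermediate
3 | 4-methoxybenzyl chloride | COc1ccc(CCl)cc1 | starting material
4 | 5-bromo-1-iodo-3-methoxy-2-[(4-methoxyphenyl)methoxy]benzene | Ic1cc(Br)cc(OC)c1OCc1ccc(OC)cc1 | intermediate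
5 | ethyl diazoacetate | CCOC(=O)C=[N+]=[N-] | starting material
6 | ethyl 2-{5-bromo-3-methoxy-2-[(4-methoxyphenyl)methoxy]phenyl}-2-diazoacetate | CCOC(=O)C(=[N+]=[N-])c1cc(Br)cc(OC)c1OCc1ccc(OC)cc1 | intermediate
7 | ethyl (2R,3S)-5-bromo-7-methoxy-2-(4-methoxyphenyl)-2,3-dihydro-1-benzofuran-3-carboxylate (cis) | Brc1cc(OC)c2c(c1)[C@H](C(=O)OCC)[C@H](c1ccc(OC)cc1)O2 | intermediate (not isolated)
8 | ethyl (2R,3R)-5-bromo-7-methoxy-2-(4-methoxyphenyl)-2,3-dihydro-1-benzofuran-3-carboxylate (trans) | Brc1cc(OC)c2c(c1)[C@@H](C(=O)OCC)[C@H](c1ccc(OC)cc1)O2 | intermediate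
9 | (2R,3R)-5-bromo-N,7-dimethoxy-2-(4-methoxyphenyl)-N-methyl-2,3-dihydro-1-benzofuran-3-carboxamide | Brc1cc(OC)c2c(c1)[C@@H](C(=O)N(C)OC)[C@H](c1ccc(OC)cc1)O2 | intermediate
10 | methyl 3,5-dioxohexanoate | COC(=O)CC(=O)CC(C)=O | starting material
11 | trilithium trianion of methyl 3,5-dioxohexanoate | [Li+].[Li+].[Li+].COC(=O)[CH-]C(=O)[CH-]C(=O)[CH2-] | intermediate (not isolated)
12 | methyl 7-[(2R,3R)-5-bromo-7-methoxy-2-(4-methoxyphenyl)-2,3-dihydro-1-benzofuran-3-yl]-3,5,7-trioxoheptanoate | Brc1cc(OC)c2c(c1)[C@@H](C(=O)CC(=O)CC(=O)CC(=O)OC)[C@H](c1ccc(OC)cc1)O2 | intermediate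
13 | methyl 2-[(2R,3R)-5-bromo-7-methoxy-2-(4-methoxyphenyl)-2,3-dihydro-1-benzofuran-3-yl]-2-hydroxy-4,6-dioxocyclohexane-1-carboxylate (ring centres undefined) | Brc1cc(OC)c2c(c1)[C@@H](C1(O)CC(=O)CC(=O)C1C(=O)OC)[C@H](c1ccc(OC)cc1)O2 | intermediate (not isolated)
14 | methyl 2-[(2R,3R)-5-bromo-7-methoxy-2-(4-methoxyphenyl)-2,3-dihydro-1-benzofuran-3-yl]-4,6-dihydroxybenzoate | Brc1cc(OC)c2c(c1)[C@@H](c1cc(O)cc(O)c1C(=O)OC)[C@H](c1ccc(OC)cc1)O2 | intermediate
15 | 2-[(2R,3R)-5-bromo-7-methoxy-2-(4-methoxyphenyl)-2,3-dihydro-1-benzofuran-3-yl]-4,6-dihydroxybenzoic acid | Brc1cc(OC)c2c(c1)[C@@H](c1cc(O)cc(O)c1C(=O)O)[C@H](c1ccc(OC)cc1)O2 | intermediate (not isolated)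
16 | 5-[(2R,3R)-5-bromo-7-methoxy-2-(4-methoxyphenyl)-2,3-dihydro-1-benzofuran-3-yl]benzene-1,3-diol | Brc1cc(OC)c2c(c1)[C@@H](c1cc(O)cc(O)c1)[C@H](c1ccc(OC)cc1)O2 | intermediate
17 | (2R,3R)-5-bromo-3-(3,5-dimethoxyphenyl)-7-methoxy-2-(4-methoxyphenyl)-2,3-dihydro-1-benzofuran | Brc1cc(OC)c2c(c1)[C@@H](c1cc(OC)cc(OC)c1)[C@H](c1ccc(OC)cc1)O2 | intermediate
18 | 2-bromo-4,6-dimethoxybenzaldehyde | COc1cc(Br)c(C=O)c(OC)c1 | starting material
19 | 2-bromo-6-hydroxy-4-methoxybenzaldehyde | COc1cc(O)c(C=O)c(Br)c1 | intermediate
20 | 2-bromo-4-methoxy-6-[(4-methoxyphenyl)methoxy]benzaldehyde | COc1ccc(COc2cc(OC)cc(Br)c2C=O)cc1 | intermediate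
21 | [(2R,3R)-3-(3,5-dimethoxyphenyl)-7-methoxy-2-(4-methoxyphenyl)-2,3-dihydro-1-benzofuran-5-yl]lithium | [Li]c1cc(OC)c2c(c1)[C@@H](c1cc(OC)cc(OC)c1)[C@H](c1ccc(OC)cc1)O2 | intermediate (not isolated)
22 | {2-bromo-4-methoxy-6-[(4-methoxyphenyl)methoxy]phenyl}[(2R,3R)-3-(3,5-dimethoxyphenyl)-7-methoxy-2-(4-methoxyphenyl)-2,3-dihydro-1-benzofuran-5-yl]methanol (carbinol epimers) | OC(c1c(Br)cc(OC)cc1OCc1ccc(OC)cc1)c1cc(OC)c2c(c1)[C@@H](c1cc(OC)cc(OC)c1)[C@H](c1ccc(OC)cc1)O2 | intermediate
23 | {2-bromo-4-methoxy-6-[(4-methoxyphenyl)methoxy]phenyl}[(2R,3R)-3-(3,5-dimethoxyphenyl)-7-methoxy-2-(4-methoxyphenyl)-2,3-dihydro-1-benzofuran-5-yl]methanone | O=C(c1c(Br)cc(OC)cc1OCc1ccc(OC)cc1)c1cc(OC)c2c(c1)[C@@H](c1cc(OC)cc(OC)c1)[C@H](c1ccc(OC)cc1)O2 | intermediate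
24 | hydrazone of 23 | NN=C(c1c(Br)cc(OC)cc1OCc1ccc(OC)cc1)c1cc(OC)c2c(c1)[C@@H](c1cc(OC)cc(OC)c1)[C@H](c1ccc(OC)cc1)O2 | intermediate
25 | diaryldiazomethane from 24 | [N-]=[N+]=C(c1c(Br)cc(OC)cc1OCc1ccc(OC)cc1)c1cc(OC)c2c(c1)[C@@H](c1cc(OC)cc(OC)c1)[C@H](c1ccc(OC)cc1)O2 | intermediate (not isolated)
26 | (2R,3S)-4-bromo-3-[(2R,3R)-3-(3,5-dimethoxyphenyl)-7-methoxy-2-(4-methoxyphenyl)-2,3-dihydro-1-benzofuran-5-yl]-6-methoxy-2-(4-methoxyphenyl)-2,3-dihydro-1-benzofuran (ring A cis) | Brc1cc(OC)cc2c1[C@H](c1cc(OC)c3c(c1)[C@@H](c1cc(OC)cc(OC)c1)[C@H](c1ccc(OC)cc1)O3)[C@H](c1ccc(OC)cc1)O2 | intermediate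
27 | 5-[(2R,3R)-5-[(2S,3S)-4-bromo-6-hydroxy-2-(4-hydroxyphenyl)-2,3-dihydro-1-benzofuran-3-yl]-7-hydroxy-2-(4-hydroxyphenyl)-2,3-dihydro-1-benzofuran-3-yl]benzene-1,3-diol | Brc1cc(O)cc2c1[C@H](c1cc(O)c3c(c1)[C@@H](c1cc(O)cc(O)c1)[C@H](c1ccc(O)cc1)O3)[C@@H](c1ccc(O)cc1)O2 | intermediate
28 | hexakis(tert-butyldimethylsilyl) ether of 27 | Brc1cc(O[Si](C)(C)C(C)(C)C)cc2c1[C@H](c1cc(O[Si](C)(C)C(C)(C)C)c3c(c1)[C@@H](c1cc(O[Si](C)(C)C(C)(C)C)cc(O[Si](C)(C)C(C)(C)C)c1)[C@H](c1ccc(O[Si](C)(C)C(C)(C)C)cc1)O3)[C@@H](c1ccc(O[Si](C)(C)C(C)(C)C)cc1)O2 | intermediate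
29 | tert-butyl(4-ethynylphenoxy)dimethylsilane | C#Cc1ccc(O[Si](C)(C)C(C)(C)C)cc1 | starting material
30 | heptakis(tert-butyldimethylsilyl) diarylalkyne (28 with C4 bromine replaced by the arylethynyl group) | CC(C)(C)[Si](C)(C)Oc1ccc(C#Cc2cc(O[Si](C)(C)C(C)(C)C)cc3c2[C@H](c2cc(O[Si](C)(C)C(C)(C)C)c4c(c2)[C@@H](c2cc(O[Si](C)(C)C(C)(C)C)cc(O[Si](C)(C)C(C)(C)C)c2)[C@H](c2ccc(O[Si](C)(C)C(C)(C)C)cc2)O4)[C@@H](c2ccc(O[Si](C)(C)C(C)(C)C)cc2)O3)cc1 | intermediate
31 | heptakis(tert-butyldimethylsilyl) ether of the target, (Z)-alkene | CC(C)(C)[Si](C)(C)Oc1ccc(/C=C\c2cc(O[Si](C)(C)C(C)(C)C)cc3c2[C@H](c2cc(O[Si](C)(C)C(C)(C)C)c4c(c2)[C@@H](c2cc(O[Si](C)(C)C(C)(C)C)cc(O[Si](C)(C)C(C)(C)C)c2)[C@H](c2ccc(O[Si](C)(C)C(C)(C)C)cc2)O4)[C@@H](c2ccc(O[Si](C)(C)C(C)(C)C)cc2)O3)cc1 | intermediate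
32 | 5-[(2R,3R)-7-hydroxy-5-[(2S,3S)-6-hydroxy-2-(4-hydroxyphenyl)-4-[(Z)-2-(4-hydroxyphenyl)ethenyl]-2,3-dihydro-1-benzofuran-3-yl]-2-(4-hydroxyphenyl)-2,3-dihydro-1-benzofuran-3-yl]benzene-1,3-diol | Oc1ccc(/C=C\c2cc(O)cc3c2[C@H](c2cc(O)c4c(c2)[C@@H](c2cc(O)cc(O)c2)[C@H](c2ccc(O)cc2)O4)[C@@H](c2ccc(O)cc2)O3)cc1 | target

## Step count and least certain steps

Total: 20 steps. Longest linear sequence: 18 steps (steps 1 to 9 and 12 to 20, from 1); steps 10 and 11 are the side branch to 20.

Step 7 (key step). What may go wrong: closure through the wrong pair of atoms (Claisen condensation to an acylphloroglucinol, or attack by enol oxygen and lactonisation to pyrones), slow addition to the hindered alpha-branched C7 carbonyl with chain scission by hydroxide taking over, or erosion of C3' by enolisation. Fallback: the carboxyl end is locked in a dioxinone ring so that only the aldol path is open. It sets out from 9 and comes back at 16. 2,2,6-Trimethyl-4H-1,3-dioxin-4-one is C-acetylated (LiN(SiMe3)2, acetyl chloride) to 2,2-dimethyl-6-(2-oxopropyl)-4H-1,3-dioxin-4-one F1. Its dianion (LiN(i-Pr)2, 2 equiv) is acylated by 9 to the diketo-dioxinone F2. Triethylamine in CH2Cl2 then brings about the aldol closure and dehydration to the benzodioxinone F3, which is opened and decarboxylated under the conditions of step 8 (through 15) to give 16.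

Step 15. What may go wrong: poor facial selectivity at the carbene because the ortho bromine twists the aryl group out of the geometry on which the catalyst was optimised, azine formation from the diazo compound, or low diastereoselectivity. Fallback: a (4+1) annulation of an ortho-quinone methide that needs no hydrazone or carbene and gives the trans ring directly. It sets out from 19 and from 17 (as its aryllithium 21) and comes back at 27. 19 is converted into its tert-butyl carbonate F4 (Boc2O, DMAP cat.). Addition of 21 at −78 °C and warming lets the carbonate migrate to the new alkoxide and leave, giving the ortho-quinone methide F5 in the flask. The ylide from (4-methoxybenzyl)dimethylsulfonium tetrafluoroborate F6 (from 3, dimethyl sulfide and AgBF4; deprotonated with LiN(SiMe3)2) adds to the methide carbon and the phenoxide displaces dimethyl sulfide. This gives the trans hexamethyl ether F7 together with its ring A antipodal diastereomer F8. The two are diastereomers because of ring B and are separated by chromatography, unless an enantiopure sulfonium salt makes this unnecessary. F7 is demethylated as in step 16 to 27. Absolute control of ring A is given up in this fallback in exchange for reliability.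

Step 14. What may go wrong: slow or incomplete condensation at the di-ortho-substituted carbonyl, and at the temperature needed, attack of the hydrazone nitrogen on the ortho bromide. Fallback: the C=N bond is installed during the union and not by condensation. It sets out from 20 and 17 (as 21) and comes back at 24. 20 is converted into the nitrile F9 (hydroxylamine-O-sulfonic acid, water/THF). 21 is added to F9 at −78 to 0 °C with inverse addition and a methanol quench gives the N–H ketimine F10. Transimination with hydrazine hydrate and acetic acid in ethanol at 40 °C, much easier than condensation with the ketone, gives 24.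

Step 16. What may go wrong: incomplete dealkylation, irreversible capture of the benzylic cation by an electron-rich ring, loss of the C3 proton from that cation (which would scramble C3), or incomplete equilibration of C2. Fallback: the two tasks are separated and the dealkylation is moved to a push–pull reagent that works at low temperature. It sets out from 26 and comes back at 27. BCl3 with Bu4NI in CH2Cl2 at −78 to 0 °C removes the methyl groups by iodide attack on the boron-complexed ether and gives the cis hexaphenol F11. F11 is then equilibrated at C2 with dilute HCl in methanol/THF at rt; with the free para-hydroxyl the ring opens and recloses through a para-quinone methide under much milder acid, giving 27.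

Step 6. What may go wrong: proton transfer from C3' of 9 to the very basic trianion in place of acylation, or reaction at an internal carbanion. Fallback: the chain is built in stages with a less basic nucleophile. It sets out from 9 and comes back at 12. The dianion of pentane-2,4-dione (LiN(i-Pr)2, 2 equiv) is acylated by 9 to the triketone F12. Its trianion (LiN(i-Pr)2, 3.1 equiv, −78 to −30 °C to limit attack on the aryl bromide) is carboxylated with CO2 to the triketo acid F13, which is esterified with Me3SiCHN2 in toluene/methanol to 12.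

Step 3. What may go wrong: slow coupling next to the ortho benzyloxy group, with palladium-induced loss of nitrogen from the diazo ester taking over. Fallback: the diazo group is introduced after the aryl–carbon bond. It sets out from 4 and comes back at 6. Copper-catalysed arylation of ethyl acetoacetate (CuI, 2-picolinic acid, Cs2CO3, 1,4-dioxane, 70 °C; the aryl bromide is not touched) gives the aryl acetoacetate F14. Deacetylative diazo transfer with 4-acetamidobenzenesulfonyl azide and DBU in MeCN gives 6.

## Further compounds

F1 | step 7 | 2,2-dimethyl-6-(2-oxopropyl)-4H-1,3-dioxin-4-one | CC(=O)CC1=CC(=O)OC(C)(C)O1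
F2 | step 7 | 6-{4-[(2R,3R)-5-bromo-7-methoxy-2-(4-methoxyphenyl)-2,3-dihydro-1-benzofuran-3-yl]-2,4-dioxobutyl}-2,2-dimethyl-4H-1,3-dioxin-4-one | Brc1cc(OC)c2c(c1)[C@@H](C(=O)CC(=O)CC1=CC(=O)OC(C)(C)O1)[C@H](c1ccc(OC)cc1)O2
F3 | step 7 | 5-[(2R,3R)-5-bromo-7-methoxy-2-(4-methoxyphenyl)-2,3-dihydro-1-benzofuran-3-yl]-7-hydroxy-2,2-dimethyl-4H-1,3-benzodioxin-4-one | Brc1cc(OC)c2c(c1)[C@@H](c1cc(O)cc3OC(C)(C)OC(=O)c13)[C@H](c1ccc(OC)cc1)O2
F4 | step 15 | 3-bromo-2-formyl-5-methoxyphenyl tert-butyl carbonate | COc1cc(OC(=O)OC(C)(C)C)c(C=O)c(Br)c1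
F5 | step 15 | 5-bromo-6-{[(2R,3R)-3-(3,5-dimethoxyphenyl)-7-methoxy-2-(4-methoxyphenyl)-2,3-dihydro-1-benzofuran-5-yl]methylidene}-3-methoxycyclohexa-2,4-dien-1-one | O=C1C=C(OC)C=C(Br)C1=Cc1cc(OC)c2c(c1)[C@@H](c1cc(OC)cc(OC)c1)[C@H](c1ccc(OC)cc1)O2
F6 | step 15 | (4-methoxybenzyl)dimethylsulfonium tetrafluoroborate | COc1ccc(C[S+](C)C)cc1.F[B-](F)(F)F
F7 | step 15 | (2S,3S)-4-bromo-3-[(2R,3R)-3-(3,5-dimethoxyphenyl)-7-methoxy-2-(4-methoxyphenyl)-2,3-dihydro-1-benzofuran-5-yl]-6-methoxy-2-(4-methoxyphenyl)-2,3-dihydro-1-benzofuran | Brc1cc(OC)cc2c1[C@H](c1cc(OC)c3c(c1)[C@@H](c1cc(OC)cc(OC)c1)[C@H](c1ccc(OC)cc1)O3)[C@@H](c1ccc(OC)cc1)O2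
F8 | step 15 | (2R,3R)-4-bromo-3-[(2R,3R)-3-(3,5-dimethoxyphenyl)-7-methoxy-2-(4-methoxyphenyl)-2,3-dihydro-1-benzofuran-5-yl]-6-methoxy-2-(4-methoxyphenyl)-2,3-dihydro-1-benzofuran | Brc1cc(OC)cc2c1[C@@H](c1cc(OC)c3c(c1)[C@@H](c1cc(OC)cc(OC)c1)[C@H](c1ccc(OC)cc1)O3)[C@H](c1ccc(OC)cc1)O2
F9 | step 14 | 2-bromo-4-methoxy-6-[(4-methoxyphenyl)methoxy]benzonitrile | COc1ccc(COc2cc(OC)cc(Br)c2C#N)cc1
F10 | step 14 | {2-bromo-4-methoxy-6-[(4-methoxyphenyl)methoxy]phenyl}[(2R,3R)-3-(3,5-dimethoxyphenyl)-7-methoxy-2-(4-methoxyphenyl)-2,3-dihydro-1-benzofuran-5-yl]methanimine | N=C(c1c(Br)cc(OC)cc1OCc1ccc(OC)cc1)c1cc(OC)c2c(c1)[C@@H](c1cc(OC)cc(OC)c1)[C@H](c1ccc(OC)cc1)O2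
F11 | step 16 | 5-[(2R,3R)-5-[(2R,3S)-4-bromo-6-hydroxy-2-(4-hydroxyphenyl)-2,3-dihydro-1-benzofuran-3-yl]-7-hydroxy-2-(4-hydroxyphenyl)-2,3-dihydro-1-benzofuran-3-yl]benzene-1,3-diol | Brc1cc(O)cc2c1[C@H](c1cc(O)c3c(c1)[C@@H](c1cc(O)cc(O)c1)[C@H](c1ccc(O)cc1)O3)[C@H](c1ccc(O)cc1)O2
F12 | step 6 | 1-[(2R,3R)-5-bromo-7-methoxy-2-(4-methoxyphenyl)-2,3-dihydro-1-benzofuran-3-yl]hexane-1,3,5-trione | Brc1cc(OC)c2c(c1)[C@@H](C(=O)CC(=O)CC(C)=O)[C@H](c1ccc(OC)cc1)O2
F13 | step 6 | 7-[(2R,3R)-5-bromo-7-methoxy-2-(4-methoxyphenyl)-2,3-dihydro-1-benzofuran-3-yl]-3,5,7-trioxoheptanoic acid | Brc1cc(OC)c2c(c1)[C@@H](C(=O)CC(=O)CC(=O)CC(=O)O)[C@H](c1ccc(OC)cc1)O2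
F14 | step 3 | ethyl 2-{5-bromo-3-methoxy-2-[(4-methoxyphenyl)methoxy]phenyl}-3-oxobutanoate | CCOC(=O)C(C(C)=O)c1cc(Br)cc(OC)c1OCc1ccc(OC)cc1
A1 | alternative 1 | 5-chloro-3-diazo-7-methoxy-2-(4-methoxyphenyl)chroman-4-one, C2 arranged as in the target | Clc1cc(OC)cc2c1C(=O)C(=[N+]=[N-])[C@@H](c1ccc(OC)cc1)O2
A2 | alternative 1 | methyl (2S,3S)-4-chloro-6-methoxy-2-(4-methoxyphenyl)-2,3-dihydro-1-benzofuran-3-carboxylate | Clc1cc(OC)cc2c1[C@H](C(=O)OC)[C@@H](c1ccc(OC)cc1)O2
A3 | alternative 2 | methyl 3-[1-(3,5-dimethoxyphenyl)-2-(4-methoxyphenyl)-2-oxoethyl]-4-fluoro-5-methoxybenzoate (racemic) | COC(=O)c1cc(OC)c(F)c(c1)C(c1cc(OC)cc(OC)c1)C(=O)c1ccc(OC)cc1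
A4 | alternative 2 | methyl (2R,3R)-3-(3,5-dimethoxyphenyl)-7-methoxy-2-(4-methoxyphenyl)-2,3-dihydro-1-benzofuran-5-carboxylate | COC(=O)c1cc(OC)c2c(c1)[C@@H](c1cc(OC)cc(OC)c1)[C@H](c1ccc(OC)cc1)O2
A5 | alternative 3 | 3-[(4-methoxyphenyl)ethynyl]cyclobut-2-en-1-one carrying on C4 the 2-(tert-butyldimethylsilyloxy)-2-(4-methoxyphenyl)-1-(ring B aryl)ethyl side chain (C4 undefined) | O=C1C=C(C#Cc2ccc(OC)cc2)C1[C@H](c1cc(OC)c3c(c1)[C@@H](c1cc(OC)cc(OC)c1)[C@H](c1ccc(OC)cc1)O3)[C@@H](c1ccc(OC)cc1)O[Si](C)(C)C(C)(C)C
A6 | alternative 3 | (triisopropylsiloxy)ethyne | C#CO[Si](C(C)C)(C(C)C)C(C)C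
A7 | alternative 3 | ring A phenol with arylethynyl group, triisopropylsilyloxy group and the C3/C2 side chain in place | COc1ccc(C#Cc2cc(O[Si](C(C)C)(C(C)C)C(C)C)cc(O)c2[C@H](c2cc(OC)c3c(c2)[C@@H](c2cc(OC)cc(OC)c2)[C@H](c2ccc(OC)cc2)O3)[C@@H](c2ccc(OC)cc2)O[Si](C)(C)C(C)(C)C)cc1
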